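**Remark on the chemistry:** the SMILES of the target contains no stereocentre and the flavonol is achiral, so there is no enantiomer to select. The only sp3 stereocentre on the route (C3 of 14) is racemic and is erased in the same flask.

Abbreviations: SEM = 2-(trimethylsilyl)ethoxymethyl, and "SEM-oxy" = OCH2OCH2CH2SiMe3. Prenyl = 3-methylbut-2-enyl. Flavone numbering is used for the target and its precursors.

## Analysis of the target

Target 16 is a flavonol, a 4H-chromen-4-one in which benzo ring A is fused to pyranone ring C. It carries a 4-oxygenated phenyl ring B at C2 and a hydroxyl at C3. It has no stereocentre, so the whole problem is one of placing substituents.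

Ring A bears oxygen at every position except C6. O5 and O7 are free, O8 is methylated and O1 (on C8a) belongs to ring C. Four oxygens on one benzene ring must therefore be told apart, and ring closure through the wrong ortho oxygen would give the 6-methoxy isomer.

Among the remaining acidic positions only O4' carries the prenyl group. The 7-OH is the most acidic, so late selective alkylation is not realistic, and both alkyl groups have to sit in the fragments before assembly.

The aryl prenyl ether is the most fragile group:
- Brønsted and Lewis acids cleave or rearrange it.
- Hydrogenation and peracids attack its alkene.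
- Strong heating triggers a Claisen rearrangement.
- Palladium(0) can ionise it.

The free flavonol anion is degraded by oxygen in base, and C6 of the freed ring A is nucleophilic. This rules out acid-labile or hydrogenolysable masks at the end and points to fluoride-labile ones.

The strategy rests on C4 of ring C. Its only carbon neighbours are C4a of ring A (flanked by the oxygenated C5 and C8a) and C3 (which already bears oxygen). C4 is therefore a one-carbon unit at the oxidation level of carbon monoxide. It can be inserted between a halide at C4a and the α-carbon of an α-oxygenated ketone that brings C3, O3, C2 and ring B.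

## Retrosynthetic reasoning

**16 to 15.** The three O–H bonds at O3, O5 and O7 are traced back to SEM ethers in 15. One kind of mask on all three oxygens allows a single final operation. A silicon-triggered mask is the one type whose removal needs neither acid nor hydrogenation nor an oxidant, so the methyl and prenyl ethers of 16 are left alone.

**15 to 8, 12 and 13.** Ring C is taken apart at O1–C2, C3–C4 and C4–C4a.
- Cutting O1–C2 by formal hydration gives the open 2-alkoxy-1,3-diketone 14.
- Cutting both bonds at C4 of 14 leaves iodophenol 8, carbon monoxide 13 and α-(SEM-oxy) ketone 12.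
- These bonds are chosen because they split the molecule into two halves of equal size that each carry their own alkyl ether.
- O3 travels with the ketone, so no later oxidation at C3 is needed.
- Ring A needs no carbon substituent at the hindered C4a.
- The forward reaction has to form an aroylpalladium species from 8 and 13, join it to the enolate carbon of 12, and then let the only free phenol (O8a) condense on the C2 ketone.

**8 to 7.** The C4a–I bond is cut. Iodine is put in last on ring A because it would not survive the reductive unmasking of the phenol. The forward step has to choose the position next to the hydroxyl over the one between the two SEM-oxy groups.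

**7 to 6 to 5.** The free phenol of 7 is traced to the benzyl ether 6, and the O8–CH3 bond of 6 to the phenol 5. A benzyl group marks the oxygen that will become O1 while its neighbour is methylated. It is orthogonal to SEM and methyl, and it is removed while the molecule still holds no iodine and no alkene.

**5 to 3 (through 4).** The C8–O bond is traced to a C–CHO bond. The aldehyde carbon of a phloroglucinol aldehyde sits exactly where the fourth oxygen is wanted. A peracid-induced aryl migration exchanges carbon for oxygen there, with formate 4 as the relay. This avoids any direct oxidation of the electron-rich ring.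

**3 to 2 to 1.** The benzyl and the two SEM ethers are removed in turn, which leads to the symmetrical aldehyde 1. The aldehyde does the differentiation. After the para and one ortho hydroxyl are capped, the last ortho hydroxyl of 2 is held in a hydrogen bond and stays free for benzylation.

**12 to 11 to 9 and 10.** The O3–SEM bond and then the O4'–prenyl bond are cut. Ketol 9 already holds C2, C3, O3 and ring B. The large acidity gap between its phenol and its primary alcohol lets 10 go on to O4' first and the SEM group on to O3 second.

## Alternatives that were turned down

**Alternative 1:** The C4–C4a bond of the protected dihydroflavonol A1 is cut. This leads back to the iodo ester A2, in which O1–C2 and C2–C3 already exist. In the forward sense, iodine–magnesium exchange at C4a of A2 gives an arylmagnesium species that attacks the tethered methyl ester and closes ring C.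

*For it:* the closure is intramolecular, the exchange is dependable, no palladium comes near the prenyl ether and no gas is handled. The 8-methoxy pattern is locked as firmly as in the chosen route because O1 is already bound to C2. On the reliability of the ring-closing event itself this plan is the stronger one.

*Against it:*
- A2 has to be made from 8 by alkylating a doubly ortho-substituted phenol at a secondary benzylic carbon. The 4-alkoxyphenyl group on that carbon favours ionisation and elimination.
- The arylmagnesium can deprotonate the ester α-position and expel the β-aryloxide.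
- A1 lies two hydrogens below the flavonol, so desilylation and a dehydrogenation next to the prenyl alkene must follow.
- The trans relationship at C2 and C3 is controlled only to be destroyed in an achiral target.

*Comparison:* the sequence is linear from 8 and clearly longer. The chosen route gives up the safety of an intramolecular acylation. In return it gains convergence, the correct oxidation level and three bonds in one flask.

**Alternative 2:** The C2=C3 and C3–C4 bonds of the 3-(2-trimethylsilylethoxy)flavone A3 are cut. This gives the O-aroylated salicyloyl chloride A4 and the alkoxymethylene ylide A5 as a one-carbon piece for C3. In the forward sense A5 is acylated by A4, and the acyl ylide then olefinates the neighbouring aryl ester carbonyl in an intramolecular Wittig reaction.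

*For it:* it is metal-free, the regiocontrol is equal because the ester sits on O8a, and the closure is driven irreversibly by phosphorus–oxygen bond formation. The O3 mask is fluoride-labile and releases no formaldehyde, which is a small advantage over the chosen route.

*Against it:*
- C4 must already be on ring A, so A4 comes from 8 by carboxylation, aroylation and activation. The iodophenol is needed anyway and three operations are added.
- Acid chloride formation generates acid next to two acetal-type ethers.
- A5 is basic. Half of it is consumed as base in the transylidation, and it can attack the aryl ester of A4 instead of the hindered acid chloride.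
- The acylated ylide is stabilised and fully substituted, yet it must form a tetrasubstituted alkene from an ester carbonyl.
- A stoichiometric phosphorus by-product is carried.

*Comparison:* the chosen route takes C4 from 13 directly and needs no activation steps.

**Alternative 3:** The O1–C8a bond of the 5,8-quinol A6 is cut, which leads to the acylhydroquinone A7 with hydrogen at C8a. In the forward sense, anodic two-electron oxidation of A7 gives the acylquinone A8. The diketone enol oxygen of A8 adds to C8a, and reductive work-up delivers A6, which then needs methylation at O8.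

*For it:* no halogen is needed and there is no differentiation of O8a, because that oxygen arrives by C–H functionalisation. Electrons serve as the oxidant. The later methylation is naturally selective because the 5-OH is chelated. In its economy of protecting groups on ring A this plan is the better one.

*Against it:*
- The prenyl alkene, the alkoxyphenyl ring and the diketone enol are all oxidisable at the anode.
- A6 is easier to oxidise than A7, so over-oxidation threatens.
- The 2-alkoxy-1,3-diketone is poorly enolised, so the oxygen nucleophile is scarce.
- A8 is a very strong electrophile that can pick up electrolyte or solvent, and its SEM-oxy group becomes a labile vinylogous ester acetal.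
- A7 itself still requires a separate C3–C4 bond formation.

*Comparison:* the chosen route forms that bond and the ring together, and it rests on a better understood catalytic cycle.

Key step: step 9

## Route

Step 1
Reactants: 1 2,4,6-trihydroxybenzaldehyde
Product: 2 2-hydroxy-4,6-bis(SEM-oxy)benzaldehyde
Conditions: SEMCl (2.1 equiv), iPr2NEt (2.5 equiv), CH2Cl2–DMF, 0 °C → rt
Reagents that add atoms: SEMCl, 2-(trimethylsilyl)ethoxymethyl chloride, C[Si](C)(C)CCOCCl
Why: Williamson-type alkylation with a chloromethyl ether; the para hydroxyl and one of the two equivalent ortho hydroxyls react. The last ortho hydroxyl is hydrogen-bonded to the aldehyde oxygen, is much less nucleophilic under amine base and should stay free, as is usual for acetal-type protection of phloroglucinol aldehydes and ketones.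

Step 2
Reactants: 2 2-hydroxy-4,6-bis(SEM-oxy)benzaldehyde
Product: 3 2-(benzyloxy)-4,6-bis(SEM-oxy)benzaldehyde
Conditions: BnBr, K2CO3, DMF, rt → 50 °C
Reagents that add atoms: benzyl bromide, BrCc1ccccc1
Why: Williamson ether synthesis; carbonate in a dipolar solvent breaks the chelate and the phenoxide is benzylated. The benzyl group marks the oxygen that becomes O1 and is orthogonal to SEM and methyl.

Step 3
Reactants: 3 2-(benzyloxy)-4,6-bis(SEM-oxy)benzaldehyde
Product: 5 2-(benzyloxy)-4,6-bis(SEM-oxy)phenol, via aryl formate 4 (not isolated)
Conditions: mCPBA, CH2Cl2, 0 °C → rt; aq. Na2S2O3/NaHCO3 wash; crude 4, K2CO3 (cat.), MeOH, 0 °C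
Reagents that add atoms: mCPBA, 3-chloroperbenzoic acid, O=C(OO)c1cccc(Cl)c1
Why: Baeyer–Villiger oxidation, the peracid form of the Dakin reaction, is used because alkaline peroxide needs a free ortho or para hydroxyl, which 3 lacks. The aryl group with three donor oxygens migrates in preference to hydride. The formate is methanolysed only after the peracid has been washed out, so the oxidisable phenol 5 never meets oxidant.

Step 4
Reactants: 5 2-(benzyloxy)-4,6-bis(SEM-oxy)phenol
Product: 6 1-(benzyloxy)-2-methoxy-3,5-bis(SEM-oxy)benzene
Conditions: MeI, K2CO3, DMF, rt, N2
Reagents that add atoms: methyl iodide, CI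
Why: Williamson methylation of the only free hydroxyl fixes the future 8-methoxy group. It is run directly after step 3 because 5 is air-sensitive.

Step 5
Reactants: 6 1-(benzyloxy)-2-methoxy-3,5-bis(SEM-oxy)benzene
Product: 7 2-methoxy-3,5-bis(SEM-oxy)phenol
Conditions: H2 (1 atm), 10% Pd/C, EtOAc, rt
Reagents that add atoms: none
Why: Hydrogenolysis of a benzyl aryl ether; SEM acetals and the methyl ether are inert. The step comes before iodine and the prenyl alkene enter, since neither would survive it.

Step 6
Reactants: 7 2-methoxy-3,5-bis(SEM-oxy)phenol
Product: 8 6-iodo-2-methoxy-3,5-bis(SEM-oxy)phenol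
Conditions: NIS (1.0 equiv), CH2Cl2, −30 → 0 °C, dark
Reagents that add atoms: N-iodosuccinimide, O=C1CCC(=O)N1I
Why: Electrophilic aromatic iodination; C6 and C4 are each activated by three oxygens, but C4 lies between two SEM-oxy groups, one of which is pushed towards it by the neighbouring methoxy group. C6 has the small hydroxyl as a neighbour, which can also hydrogen-bond to the reagent and deliver iodine. One equivalent at low temperature without acid limits di-iodination and spares the SEM groups.

Step 7
Reactants: 9 2,4'-dihydroxyacetophenone; 10 prenyl bromide
Product: 11 2-hydroxy-1-[4-(3-methylbut-2-enyloxy)phenyl]ethanone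
Conditions: K2CO3 (1.1 equiv), DMF, rt, N2
Reagents that add atoms: prenyl bromide 10 (the reactant above), CC(C)=CCBr
Why: Williamson ether synthesis; the para-acylphenol (pKa about 8) is the only group that carbonate deprotonates at room temperature, so the primary alcohol of the ketol stays free and SN2 attack occurs at the primary carbon of 10.

Step 8
Reactants: 11 2-hydroxy-1-[4-(3-methylbut-2-enyloxy)phenyl]ethanone
Product: 12 2-(SEM-oxy)-1-[4-(3-methylbut-2-enyloxy)phenyl]ethanone
Conditions: SEMCl, iPr2NEt, Bu4NI (cat.), CH2Cl2, 0 °C → rt
Reagents that add atoms: SEMCl, 2-(trimethylsilyl)ethoxymethyl chloride, C[Si](C)(C)CCOCCl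
Why: SEM protection of a primary alcohol under amine base, which is too weak to enolise the ketol. O3 receives the same fluoride-labile mask as O5 and O7.

Step 9
Reactants: 8 6-iodo-2-methoxy-3,5-bis(SEM-oxy)phenol; 12 2-(SEM-oxy)-1-[4-(3-methylbut-2-enyloxy)phenyl]ethanone; 13 carbon monoxide
Product: 15 8-methoxy-3,5,7-tris(SEM-oxy)-4'-prenyloxyflavone, via 2-(SEM-oxy)-1,3-diketone 14 (not isolated)
Conditions: 8 (1 equiv), 12 (2 equiv), NaHMDS (3.0 equiv), THF–dioxane, 0 °C; Pd(dba)2 (5 mol %), dppp (6 mol %), CO (1 atm), 80 °C; vent, then AcOH (10 equiv), 45 °C
Reagents that add atoms: carbon monoxide 13 (the reactant above), [C-]#[O+]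
Why: This is a palladium-catalysed carbonylative α-arylation of a ketone followed by cyclodehydration; the first stage is the known synthesis of 1,3-diketones from aryl iodides, CO and sodium enolates of aryl ketones, the second is the closing stage of a Baker–Venkataraman flavone synthesis, and the extensions here are the α-alkoxy group on the enolate and the unprotected ortho phenoxide. Pd(0) adds oxidatively to C4a–I of the sodium phenoxide of 8, CO inserts (helped by strain relief in the doubly ortho-substituted aryl–palladium, which also holds back direct α-arylation), the enolate of 12 replaces iodide, and C–C reductive elimination forms C4a–C4 and C3–C4. The second equivalent of enolate deprotonates 14, so the diketonate is a thermodynamic sink, and an acyl group that first lands on enolate or phenoxide oxygen remains an active ester that can be passed on to enolate carbon. NaHMDS matches the acidic protons exactly, so no free amide base is left to attack the prenyl ether, and 8 has no ortho hydrogen from which an aryne could form. On acidification the O8a hydroxyl adds to the C2 ketone (6-exo-trig), and the hemiketal loses water through an oxocarbenium ion stabilised by O1 and the 4-alkoxyphenyl group, giving the aromatic pyranone. C3 of 14 is a racemic, labile stereocentre that becomes sp2 in this dehydration, so no stereocentre has to be controlled. The 8-methoxy rather than 6-methoxy pattern is secured because O8a is the only free phenol while O5 is SEM-capped, which is why the acid stage uses the mild AcOH/NaOAc buffer formed in the flask. Oxidative addition to the aryl iodide should outrun ionisation of the trisubstituted allylic ether under CO, and heating is stopped once 8 is consumed.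

Step 10
Reactants: 15 8-methoxy-3,5,7-tris(SEM-oxy)-4'-prenyloxyflavone
Product: 16 3,5,7-trihydroxy-8-methoxy-4'-prenyloxyflavone
Conditions: TBAF (9 equiv), THF–DMPU, 50 °C, slow Ar sweep; aq. NH4Cl
Reagents that add atoms: none
Why: Fluoride attacks silicon and each SEM group fragments to fluorotrimethylsilane, ethylene and formaldehyde, expelling a stabilised aryl or enol oxide, which makes these ethers faster than alkyl SEM ethers. The methyl and prenyl ethers have no silicon trigger and are inert, and acid, which would cleave the prenyl ether, is avoided. The argon sweep carries off formaldehyde and keeps oxygen away from the flavonol anion.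

## Compound list

1 | 2,4,6-trihydroxybenzaldehyde | O=Cc1c(O)cc(O)cc1O | starting material
2 | 2-hydroxy-4,6-bis(SEM-oxy)benzaldehyde | O=Cc1c(O)cc(OCOCC[Si](C)(C)C)cc1OCOCC[Si](C)(C)C | intermediate
3 | 2-(benzyloxy)-4,6-bis(SEM-oxy)benzaldehyde | O=Cc1c(OCc2ccccc2)cc(OCOCC[Si](C)(C)C)cc1OCOCC[Si](C)(C)C | intermediate
4 | 2-(benzyloxy)-4,6-bis(SEM-oxy)phenyl formate (not isolated) | O=COc1c(OCc2ccccc2)cc(OCOCC[Si](C)(C)C)cc1OCOCC[Si](C)(C)C | intermediate
5 | 2-(benzyloxy)-4,6-bis(SEM-oxy)phenol | Oc1c(OCc2ccccc2)cc(OCOCC[Si](C)(C)C)cc1OCOCC[Si](C)(C)C | intermediate
6 | 1-(benzyloxy)-2-methoxy-3,5-bis(SEM-oxy)benzene | COc1c(OCc2ccccc2)cc(OCOCC[Si](C)(C)C)cc1OCOCC[Si](C)(C)C | intermediate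
7 | 2-methoxy-3,5-bis(SEM-oxy)phenol | COc1c(O)cc(OCOCC[Si](C)(C)C)cc1OCOCC[Si](C)(C)C | intermediate
8 | 6-iodo-2-methoxy-3,5-bis(SEM-oxy)phenol | COc1c(O)c(I)c(OCOCC[Si](C)(C)C)cc1OCOCC[Si](C)(C)C | intermediate
9 | 2,4'-dihydroxyacetophenone [2-hydroxy-1-(4-hydroxyphenyl)ethanone] | O=C(CO)c1ccc(O)cc1 | starting material
10 | prenyl bromide (1-bromo-3-methylbut-2-ene) | CC(C)=CCBr | starting material
11 | 2-hydroxy-1-[4-(3-methylbut-2-enyloxy)phenyl]ethanone | O=C(CO)c1ccc(OCC=C(C)C)cc1 | intermediate
12 | 2-(SEM-oxy)-1-[4-(3-methylbut-2-enyloxy)phenyl]ethanone | O=C(COCOCC[Si](C)(C)C)c1ccc(OCC=C(C)C)cc1 | intermediate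
13 | carbon monoxide | [C-]#[O+] | starting material
14 | 1-[2-hydroxy-3-methoxy-4,6-bis(SEM-oxy)phenyl]-2-(SEM-oxy)-3-(4-prenyloxyphenyl)propane-1,3-dione (racemic, not isolated) | COc1c(O)c(C(=O)C(OCOCC[Si](C)(C)C)C(=O)c2ccc(OCC=C(C)C)cc2)c(OCOCC[Si](C)(C)C)cc1OCOCC[Si](C)(C)C | intermediate
15 | 8-methoxy-3,5,7-tris(SEM-oxy)-4'-prenyloxyflavone | COc1c(OCOCC[Si](C)(C)C)cc(OCOCC[Si](C)(C)C)c2c(=O)c(OCOCC[Si](C)(C)C)c(-c3ccc(OCC=C(C)C)cc3)oc12 | intermediate
16 | 3,5,7-trihydroxy-8-methoxy-4'-prenyloxyflavone (achiral) | COc1c(O)cc(O)c2c(=O)c(O)c(-c3ccc(OCC=C(C)C)cc3)oc12 | target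

## Step count and least certain steps

Total step count: 10.

Longest linear sequence: 8 steps (steps 1–6, 9, 10). The ketone branch (steps 7 and 8) joins at step 9.

**Step 9 (key step).** Several processes can go wrong:
- Turnover may be slowed by chelation of the ortho phenoxide to the aroylpalladium centre.
- The acyl group may be captured at phenoxide or enolate oxygen without onward transfer, because the doubly ortho-oxygenated aroyl group is hindered.
- Palladium(0) may ionise the allylic C–O bond of the prenyl ether, which is activated by the para acyl group, and the soft diketonate may then be allylated.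
- The poorly enolised 14 may undergo retro-Claisen cleavage if water reaches it before acid.
- Premature loss of the O5 SEM group would erode the 8-/6-methoxy control.

The fallback keeps 8 and 13 but replaces the enolate with a terminal alkyne, which is the best-established carbonylative entry from 2-iodophenols to flavones, and brings in O3 afterwards. Purchased 4-ethynylphenol F1 is alkylated with 10 (K2CO3, DMF) to give 1-ethynyl-4-prenyloxybenzene F2. Compounds 8, F2 and 13 are joined under palladium catalysis in diethylamine. This is a carbonylative Sonogashira coupling with amine-mediated 6-endo closure through the free O8a, and it gives the 3-unsubstituted flavone F3. LDA at −78 °C lithiates C3 next to the C4 carbonyl, trimethyl borate gives the boronate F4, and H2O2/AcOH oxidises the C–B bond to the 3-hydroxyflavone F5. This oxidation leaves the prenyl alkene alone, whereas a dioxirane or peracid hydroxylation would not. F5 is then treated with fluoride as in step 10 and rejoins the route at 16.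

**Step 6.** Site selectivity between C6 and C4 may be poor and over-iodination may occur. Both positions are activated by three oxygens, and the preference for C6 rests only on steric shielding and on hydrogen-bond delivery.

The fallback replaces electrophilic substitution with directed ortho-metalation. It sets out from 7, which is carbamoylated (Et2NCOCl, K2CO3, MeCN) to the O-aryl N,N-diethylcarbamate F6. s-BuLi/TMEDA at −78 °C is guided by the carbamate carbonyl, a stronger director than an acetal ether, to its only free ortho position, which is also flanked by the 5-SEM-oxy group. Iodine then gives the iodocarbamate F7. Hydrolysis (NaOH, aq. EtOH, reflux), which aryl iodide and SEM ethers tolerate, rejoins the route at 8.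

**Step 10.** The peri and enol SEM ethers may cleave incompletely under tolerable conditions. Released formaldehyde may be captured at the nucleophilic C6 of the freed phloroglucinol-type phenoxide. The flavonol anion may degrade oxidatively.

The fallback divides the deprotection by mechanism. It sets out from 15, where MgBr2·OEt2 (Et2O–CH2Cl2, rt) chelates the C4 carbonyl together with O3 or O5. Bromide then opens only these two acetals, giving 3,5-dihydroxy-8-methoxy-7-(SEM-oxy)-4'-prenyloxyflavone F8, in which both new hydroxyls are hydrogen-bonded to C4=O. The single remaining, unhindered SEM group is removed with fluoride at lower temperature, so only one equivalent of formaldehyde is released in base. The route is rejoined at 16.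

**Step 1.** The reaction may give statistical under- and over-protection, because the discrimination rests only on one hydrogen bond.

The fallback makes the selectivity a deprotection problem. It sets out from 1, which is exhaustively protected (SEMCl in excess, NaH, DMF) to 2,4,6-tris(SEM-oxy)benzaldehyde F9. One equivalent of MgBr2·OEt2 chelates the aldehyde oxygen and one ortho acetal oxygen and cleaves only that group. The resulting magnesium phenoxide chelate blocks a second activation, and the route is rejoined at 2.

## Further compounds

F1 | step 9 | 4-ethynylphenol (purchased) | C#Cc1ccc(O)cc1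
F2 | step 9 | 1-ethynyl-4-(3-methylbut-2-enyloxy)benzene | C#Cc1ccc(OCC=C(C)C)cc1
F3 | step 9 | 8-methoxy-5,7-bis(SEM-oxy)-4'-prenyloxyflavone | COc1c(OCOCC[Si](C)(C)C)cc(OCOCC[Si](C)(C)C)c2c(=O)cc(-c3ccc(OCC=C(C)C)cc3)oc12
F4 | step 9 | dimethyl [8-methoxy-5,7-bis(SEM-oxy)-4'-prenyloxyflavon-3-yl]boronate | COB(OC)c1c(-c2ccc(OCC=C(C)C)cc2)oc2c(OC)c(OCOCC[Si](C)(C)C)cc(OCOCC[Si](C)(C)C)c2c1=O
F5 | step 9 | 3-hydroxy-8-methoxy-5,7-bis(SEM-oxy)-4'-prenyloxyflavone | COc1c(OCOCC[Si](C)(C)C)cc(OCOCC[Si](C)(C)C)c2c(=O)c(O)c(-c3ccc(OCC=C(C)C)cc3)oc12
F6 | step 6 | 2-methoxy-3,5-bis(SEM-oxy)phenyl N,N-diethylcarbamate | CCN(CC)C(=O)Oc1cc(OCOCC[Si](C)(C)C)cc(OCOCC[Si](C)(C)C)c1OC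
F7 | step 6 | 6-iodo-2-methoxy-3,5-bis(SEM-oxy)phenyl N,N-diethylcarbamate | CCN(CC)C(=O)Oc1c(I)c(OCOCC[Si](C)(C)C)cc(OCOCC[Si](C)(C)C)c1OC
F8 | step 10 | 3,5-dihydroxy-8-methoxy-7-(SEM-oxy)-4'-prenyloxyflavone | COc1c(OCOCC[Si](C)(C)C)cc(O)c2c(=O)c(O)c(-c3ccc(OCC=C(C)C)cc3)oc12
F9 | step 1 | 2,4,6-tris(SEM-oxy)benzaldehyde | O=Cc1c(OCOCC[Si](C)(C)C)cc(OCOCC[Si](C)(C)C)cc1OCOCC[Si](C)(C)C
A1 | alternative 1 | trans-3-(tert-butyldimethylsilyloxy)-8-methoxy-5,7-bis(SEM-oxy)-4'-prenyloxyflavanone (racemic, one enantiomer drawn) | COc1c(OCOCC[Si](C)(C)C)cc(OCOCC[Si](C)(C)C)c2c1O[C@H](c1ccc(OCC=C(C)C)cc1)[C@@H](O[Si](C)(C)C(C)(C)C)C2=O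
A2 | alternative 1 | methyl 2-(tert-butyldimethylsilyloxy)-3-[2-iodo-6-methoxy-3,5-bis(SEM-oxy)phenoxy]-3-(4-prenyloxyphenyl)propanoate (racemic, one enantiomer drawn) | COc1c(OCOCC[Si](C)(C)C)cc(OCOCC[Si](C)(C)C)c(I)c1O[C@H](c1ccc(OCC=C(C)C)cc1)[C@@H](O[Si](C)(C)C(C)(C)C)C(=O)OC
A3 | alternative 2 | 8-methoxy-3-(2-trimethylsilylethoxy)-5,7-bis(SEM-oxy)-4'-prenyloxyflavone | COc1c(OCOCC[Si](C)(C)C)cc(OCOCC[Si](C)(C)C)c2c(=O)c(OCC[Si](C)(C)C)c(-c3ccc(OCC=C(C)C)cc3)oc12
A4 | alternative 2 | 3-methoxy-2-(4-prenyloxybenzoyloxy)-4,6-bis(SEM-oxy)benzoyl chloride | COc1c(OCOCC[Si](C)(C)C)cc(OCOCC[Si](C)(C)C)c(C(=O)Cl)c1OC(=O)c1ccc(OCC=C(C)C)cc1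
A5 | alternative 2 | [2-(trimethylsilyl)ethoxy]methylenetriphenylphosphorane | C[Si](C)(C)CCOC=P(c1ccccc1)(c1ccccc1)c1ccccc1
A6 | alternative 3 | 5,8-dihydroxy-3,7-bis(SEM-oxy)-4'-prenyloxyflavone | Oc1c(OCOCC[Si](C)(C)C)cc(O)c2c(=O)c(OCOCC[Si](C)(C)C)c(-c3ccc(OCC=C(C)C)cc3)oc12
A7 | alternative 3 | 1-[2,5-dihydroxy-4-(SEM-oxy)phenyl]-2-(SEM-oxy)-3-(4-prenyloxyphenyl)propane-1,3-dione (racemic) | Oc1cc(OCOCC[Si](C)(C)C)c(O)cc1C(=O)C(OCOCC[Si](C)(C)C)C(=O)c1ccc(OCC=C(C)C)cc1
A8 | alternative 3 | 2-[2-(SEM-oxy)-3-oxo-3-(4-prenyloxyphenyl)propanoyl]-5-(SEM-oxy)-1,4-benzoquinone (racemic) | O=C1C=C(OCOCC[Si](C)(C)C)C(=O)C=C1C(=O)C(OCOCC[Si](C)(C)C)C(=O)c1ccc(OCC=C(C)C)cc1
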